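**Retrosynthetic overview**

1. The target is three (2R,3R)-epicatechin units joined twice C4(β)→C6. Both interflavan bonds are cut as Friedel–Crafts couplings of a C4 cation with C6 of an 8-bromo-capped unit (C4–OR activated first, C4–SAr second), so one protected monomer supplies all three units.
2. In that monomer ring C is cut at O1–C2 and C3–C4 together: an ortho-quinone methide of ring A plus a 1-aryl-1,2-bis(silyloxy)ethene, joined by an oxa-[4+2] cycloaddition (C2 at ketal level, C3 then a ketone).
3. Enabling feature: on phloroglucinol ring A, O1 (on C8a) and the unsubstituted C4 methylene (on C4a) are ortho, so O1=C8a–C4a=C4H2 is an o-quinone methide. C2 (bearing catechol ring B) and C3 (bearing oxygen) are an electron-rich enediol-type two-carbon partner. The acidic C2–H beside a C3 carbonyl then lets both stereocentres be set by dynamic kinetic resolution.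
4. Ring order: rings A and B are bought as arenes; ring C is formed once (key step) and ends up in all three units; then ketone → cis-alcohol, bromine cap, C4 activation, dimer, trimer, global hydrogenolysis.

Key step: step 6

Remark: flavan numbering is used (O1, C2–C4, C4a, C5–C8, C8a; ring B primed). Compounds 1 and 5 are taken as purchasable. The ligand enantiomers in step 8 are assigned by analogy with 2-alkoxy- and 2-arylcycloalkanones; the mirror-image complex would be used if the sense proved opposite.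

**Route**

Step 1
Reactants: 1 3,5-bis(benzyloxy)phenol
Product: 2 2-hydroxy-4,6-bis(benzyloxy)benzaldehyde
Conditions: MgCl2, Et3N, (CH2O)n, MeCN, reflux
Reagents that add atoms: paraformaldehyde (as formaldehyde), C=O
Why: Casnati–Skattebøl ortho-formylation; the Mg-bound phenoxide delivers formaldehyde only to the carbon next to the phenol oxygen (C2 and C6 are equivalent) and a second formaldehyde oxidises the benzylic alkoxide to the aldehyde.

Step 2
Reactants: 2 2-hydroxy-4,6-bis(benzyloxy)benzaldehyde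
Product: 3 tert-butyl [2-formyl-3,5-bis(benzyloxy)phenyl] carbonate
Conditions: Boc2O, DMAP (cat.), i-Pr2NEt, THF, 0 °C to rt
Reagents that add atoms: di-tert-butyl dicarbonate, CC(C)(C)OC(=O)OC(=O)OC(C)(C)C
Why: DMAP-catalysed O-acylation of the phenol installs the carbonate that later migrates and leaves.

Step 3
Reactants: 3 tert-butyl [2-formyl-3,5-bis(benzyloxy)phenyl] carbonate
Product: 4 tert-butyl [2-(hydroxymethyl)-3,5-bis(benzyloxy)phenyl] carbonate
Conditions: BH3·THF, THF, 0 °C; neutral aqueous work-up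
Reagents that add atoms: none
Why: chemoselective borane reduction of the aldehyde; the aryl carbonate survives and the neutral medium avoids the carbonate migration that a metal alkoxide would trigger.

Step 4
Reactants: 5 1-[3,4-bis(benzyloxy)phenyl]ethanone
Product: 6 1-[3,4-bis(benzyloxy)phenyl]-2-hydroxyethanone
Conditions: PhI(OAc)2, KOH, MeOH, 0 °C to rt; then aq. HCl, THF
Reagents that add atoms: water (supplies the new oxygen in the ketal hydrolysis; hydroxide is its net source), O
Why: hypervalent-iodine α-hydroxylation of an aryl methyl ketone through the α-hydroxy dimethyl ketal, which the acid work-up hydrolyses to the ketol.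

Step 5
Reactants: 6 1-[3,4-bis(benzyloxy)phenyl]-2-hydroxyethanone
Product: 7 (Z)-1-[3,4-bis(benzyloxy)phenyl]-1,2-bis(tert-butyldimethylsilyloxy)ethene
Conditions: TBSOTf (2.4 equiv), Et3N, CH2Cl2, 0 °C to rt
Reagents that add atoms: tert-butyldimethylsilyl triflate, CC(C)(C)[Si](C)(C)OS(=O)(=O)C(F)(F)F
Why: silyl triflate/amine O-silylation of the alcohol and soft enolisation of the aryl ketone; the Z enol ether (both oxygens cis) is expected, and its geometry has no consequence later.

Step 6
Reactants: 4 tert-butyl [2-(hydroxymethyl)-3,5-bis(benzyloxy)phenyl] carbonate; 7 (Z)-1-[3,4-bis(benzyloxy)phenyl]-1,2-bis(tert-butyldimethylsilyloxy)ethene (1.5 equiv)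
Product: 9 racemic cis-2-[3,4-bis(benzyloxy)phenyl]-5,7-bis(benzyloxy)-2,3-bis(tert-butyldimethylsilyloxy)chroman, via ortho-quinone methide 8 (not isolated)
Conditions: t-BuMgCl (1.05 equiv), PhMe, −78 °C to rt
Reagents that add atoms: none
Why: t-BuMgCl deprotonates the benzylic alcohol of 4, the alkoxide takes over the Boc group from the neighbouring phenol oxygen, and the phenoxide expels tert-butyl carbonate (E1cB) to give o-quinone methide 8 below 0 °C. 8 (heterodiene O1=C8a–C4a=C4H2) is trapped by the enediol disilyl ether 7 in an inverse-electron-demand oxa-[4+2] cycloaddition; the closest known reaction type is the low-temperature cycloaddition of anionically generated o-quinone methides with enol ethers and silyl enol ethers to give 2-alkoxychromans. Ring C is closed as a [4+2] annulation in which the C3–C4 bond runs ahead in an asynchronous transition state and the O1–C2 bond completes the six-membered ring (in the stepwise limit, 6-endo collapse of the phenoxide onto the siloxy- and aryl-stabilised cation). C2 and C3 arise as a racemic cis pair by suprafacial addition to the Z-alkene and need no control, because C3 becomes a carbonyl and C2 an epimerisable centre in step 7 and both are set in step 8. The step needs head-to-tail regioselectivity, and the substrates secure it: the methide carbon of 8 is its electrophilic terminus, and in 7 the carbon carrying aryl plus siloxy stabilises positive charge, so the other carbon (future C3) is the nucleophilic one. Only the former OBoc oxygen can take part, which fixes O1 next to an unsubstituted C8 and gives the 5,7-dioxygenated flavan.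

Step 7
Reactants: 9 racemic cis-2-[3,4-bis(benzyloxy)phenyl]-5,7-bis(benzyloxy)-2,3-bis(tert-butyldimethylsilyloxy)chroman
Product: 11 racemic 5,7-bis(benzyloxy)-2-[3,4-bis(benzyloxy)phenyl]chroman-3-one, via silyl enol ether 10 (not isolated)
Conditions: CSA (10 mol %), 4 Å molecular sieves, PhMe, 50 °C; then Bu4NF, AcOH, THF, 0 °C, under argon
Reagents that add atoms: none
Why: acid-catalysed E1 loss of silanol from the C2 siloxy ketal through the O1- and aryl-stabilised 2-arylchromanylium ion gives the conjugated enol ether 10 (ketal to enol ether, as in flav-2-ene formation), and fluoride cleavage of the O–Si bond with C-protonation at C2 gives the ketone, racemic at C2.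

Step 8
Reactants: 11 racemic 5,7-bis(benzyloxy)-2-[3,4-bis(benzyloxy)phenyl]chroman-3-one
Product: 12 (2R,3R)-5,7-bis(benzyloxy)-2-[3,4-bis(benzyloxy)phenyl]chroman-3-ol (5,7,3',4'-tetra-O-benzyl-(−)-epicatechin)
Conditions: RuCl2[(S)-xylbinap][(S)-daipen] (1 mol %), KOt-Bu (5 mol %), H2 (10 atm), i-PrOH/PhMe, 25 °C
Reagents that add atoms: none
Why: Noyori asymmetric hydrogenation under dynamic kinetic resolution; C2–H is α to the ketone, benzylic and α to O1, so the enantiomers of 11 should interconvert through the enolate faster than the slow one is reduced, and the catalyst delivers hydride to C3 of the 2R ketone anti to the 2-aryl group, which sets 3R and with it 2R (2,3-cis).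

Step 9
Reactants: 12 5,7,3',4'-tetra-O-benzyl-(−)-epicatechin
Product: 13 8-bromo-5,7,3',4'-tetra-O-benzyl-(−)-epicatechin
Conditions: NBS (1.0 equiv), CH2Cl2, −40 to 0 °C
Reagents that add atoms: N-bromosuccinimide, O=C1CCC(=O)N1Br
Why: electrophilic aromatic bromination; C8 (between O1 and one benzyloxy group) is more accessible than C6 (between two benzyloxy groups), the established selectivity for 5,7-di-O-benzylflavans.

Step 10
Reactants: 13 8-bromo-5,7,3',4'-tetra-O-benzyl-(−)-epicatechin
Product: 14 8-bromo-5,7,3',4'-tetra-O-benzyl-4β-(2-ethoxyethoxy)epicatechin (C4–O trans to 3-OH)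
Conditions: DDQ (2 equiv), 2-ethoxyethanol, CH2Cl2, rt
Reagents that add atoms: 2-ethoxyethanol, CCOCCO
Why: DDQ abstracts hydride from C4 (cation stabilised by the 5- and 7-oxygens of ring A) and the alcohol adds anti to the pseudoaxial 3-OH, giving the 4β ether.

Step 11
Reactants: 14 8-bromo-5,7,3',4'-tetra-O-benzyl-4β-(2-ethoxyethoxy)epicatechin
Product: 15 8-bromo-5,7,3',4'-tetra-O-benzyl-4β-[(2,6-dimethylphenyl)sulfanyl]epicatechin
Conditions: 2,6-dimethylbenzenethiol (5 equiv), BF3·OEt2, CH2Cl2, −78 to −40 °C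
Reagents that add atoms: 2,6-dimethylbenzenethiol, Cc1cccc(C)c1S
Why: Lewis acid ionisation of the C4 acetal-type ether and capture of the cation by the thiol anti to the 3-OH (SN1 thiolysis) gives the 4β thioether, a latent leaving group inert to hard Lewis acids.

Step 12
Reactants: 14 8-bromo-5,7,3',4'-tetra-O-benzyl-4β-(2-ethoxyethoxy)epicatechin (added slowly); 15 8-bromo-5,7,3',4'-tetra-O-benzyl-4β-[(2,6-dimethylphenyl)sulfanyl]epicatechin (3 equiv)
Product: 16 [8-bromo-5,7,3',4'-tetra-O-benzylepicatechin]-(4β→6)-[8-bromo-5,7,3',4'-tetra-O-benzyl-4β-[(2,6-dimethylphenyl)sulfanyl]epicatechin]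
Conditions: BF3·OEt2, CH2Cl2, −78 °C
Reagents that add atoms: none
Why: Friedel–Crafts C-arylation of the C4 cation from 14; the C4–S bond of 15 is not ionised by the hard Lewis acid (orthogonal activation), its C8 is bromine-capped so only C6 can attack, and approach anti to the 3-OH sets the 4β configuration.

Step 13
Reactants: 16 dimeric thioether; 13 8-bromo-5,7,3',4'-tetra-O-benzyl-(−)-epicatechin (3 equiv)
Product: 17 [8-bromo-tetra-O-benzylepicatechin]-(4β→6)-[8-bromo-tetra-O-benzylepicatechin]-(4β→6)-[8-bromo-tetra-O-benzylepicatechin]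
Conditions: AgBF4, THF, 0 °C, dark
Reagents that add atoms: none
Why: thiophilic activation of the C4–S bond by AgBF4 gives the C4 cation of the middle unit, which is captured by C6 of 13 (C8 capped) from the face anti to the 3-OH, as in AgBF4-promoted couplings of 4-thioflavans.

Step 14
Reactants: 17 protected trimer
Product: 18 (−)-epicatechin-(4β→6)-(−)-epicatechin-(4β→6)-(−)-epicatechin (upper and middle units 2R,3R,4S; lower unit 2R,3R)
Conditions: H2 (1 atm), Pd(OH)2/C, Et3N, THF/MeOH/H2O, rt
Reagents that add atoms: none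
Why: hydrogenolysis of the twelve benzyl ethers and the three aryl C–Br bonds; Et3N buffers the HBr so the acid-labile interflavan bonds survive, and no stereocentre is touched.

**Compound list**

1 | 3,5-bis(benzyloxy)phenol | Oc1cc(OCc9ccccc9)cc(OCc9ccccc9)c1 | starting material
2 | 2-hydroxy-4,6-bis(benzyloxy)benzaldehyde | O=Cc1c(O)cc(OCc9ccccc9)cc1OCc9ccccc9 | intermediate
3 | tert-butyl [2-formyl-3,5-bis(benzyloxy)phenyl] carbonate | O=Cc1c(OC(=O)OC(C)(C)C)cc(OCc9ccccc9)cc1OCc9ccccc9 | intermediate
4 | tert-butyl [2-(hydroxymethyl)-3,5-bis(benzyloxy)phenyl] carbonate | OCc1c(OC(=O)OC(C)(C)C)cc(OCc9ccccc9)cc1OCc9ccccc9 | intermediate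
5 | 1-[3,4-bis(benzyloxy)phenyl]ethanone | CC(=O)c1ccc(OCc9ccccc9)c(OCc9ccccc9)c1 | starting material
6 | 1-[3,4-bis(benzyloxy)phenyl]-2-hydroxyethanone | O=C(CO)c1ccc(OCc9ccccc9)c(OCc9ccccc9)c1 | intermediate
7 | (Z)-1-[3,4-bis(benzyloxy)phenyl]-1,2-bis(tert-butyldimethylsilyloxy)ethene | CC(C)(C)[Si](C)(C)O/C=C(\O[Si](C)(C)C(C)(C)C)c1ccc(OCc9ccccc9)c(OCc9ccccc9)c1 | intermediate
8 | 3,5-bis(benzyloxy)-6-methylidenecyclohexa-2,4-dien-1-one (o-quinone methide) | C=C1C(=O)C=C(OCc9ccccc9)C=C1OCc9ccccc9 | intermediate (not isolated)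
9 | racemic cis-2-[3,4-bis(benzyloxy)phenyl]-5,7-bis(benzyloxy)-2,3-bis(tert-butyldimethylsilyloxy)chroman (one enantiomer drawn) | CC(C)(C)[Si](C)(C)O[C@H]1Cc2c(OCc9ccccc9)cc(OCc9ccccc9)cc2O[C@]1(O[Si](C)(C)C(C)(C)C)c1ccc(OCc9ccccc9)c(OCc9ccccc9)c1 | intermediate
10 | 2-[3,4-bis(benzyloxy)phenyl]-5,7-bis(benzyloxy)-3-(tert-butyldimethylsilyloxy)-4H-chromene | CC(C)(C)[Si](C)(C)OC1=C(c3ccc(OCc9ccccc9)c(OCc9ccccc9)c3)Oc2cc(OCc9ccccc9)cc(OCc9ccccc9)c2C1 | intermediate (not isolated)
11 | racemic 5,7-bis(benzyloxy)-2-[3,4-bis(benzyloxy)phenyl]chroman-3-one | O=C1Cc2c(OCc9ccccc9)cc(OCc9ccccc9)cc2OC1c1ccc(OCc9ccccc9)c(OCc9ccccc9)c1 | intermediate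
12 | 5,7,3',4'-tetra-O-benzyl-(−)-epicatechin (2R,3R) | C(c9ccccc9)Oc1cc(OCc9ccccc9)c2c(c1)O[C@H](c1ccc(OCc9ccccc9)c(OCc9ccccc9)c1)[C@H](O)C2 | intermediate
13 | 8-bromo-5,7,3',4'-tetra-O-benzyl-(−)-epicatechin | C(c9ccccc9)Oc1cc(OCc9ccccc9)c2c(c1Br)O[C@H](c1ccc(OCc9ccccc9)c(OCc9ccccc9)c1)[C@H](O)C2 | intermediate
14 | 8-bromo-5,7,3',4'-tetra-O-benzyl-4β-(2-ethoxyethoxy)epicatechin | C(c9ccccc9)Oc1cc(OCc9ccccc9)c2c(c1Br)O[C@H](c1ccc(OCc9ccccc9)c(OCc9ccccc9)c1)[C@H](O)[C@H]2OCCOCC | intermediate
15 | 8-bromo-5,7,3',4'-tetra-O-benzyl-4β-[(2,6-dimethylphenyl)sulfanyl]epicatechin | C(c9ccccc9)Oc1cc(OCc9ccccc9)c2c(c1Br)O[C@H](c1ccc(OCc9ccccc9)c(OCc9ccccc9)c1)[C@H](O)[C@H]2Sc1c(C)cccc1C | intermediate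
16 | upper 8-bromo-tetra-O-benzylepicatechin linked 4β→6 to 8-bromo-tetra-O-benzyl-4β-(2,6-dimethylphenylsulfanyl)epicatechin | C(c9ccccc9)Oc1cc(OCc9ccccc9)c2c(c1Br)O[C@H](c1ccc(OCc9ccccc9)c(OCc9ccccc9)c1)[C@H](O)[C@H]2c1c(OCc9ccccc9)c(Br)c2c(c1OCc9ccccc9)[C@H](Sc3c(C)cccc3C)[C@@H](O)[C@@H](c1ccc(OCc9ccccc9)c(OCc9ccccc9)c1)O2 | intermediate
17 | tris(8-bromo-5,7,3',4'-tetra-O-benzylepicatechin) linked 4β→6 and 4β→6 | C(c9ccccc9)Oc1cc(OCc9ccccc9)c2c(c1Br)O[C@H](c1ccc(OCc9ccccc9)c(OCc9ccccc9)c1)[C@H](O)[C@H]2c1c(OCc9ccccc9)c(Br)c2c(c1OCc9ccccc9)[C@H](c1c(OCc9ccccc9)c(Br)c3c(c1OCc9ccccc9)C[C@@H](O)[C@@H](c1ccc(OCc9ccccc9)c(OCc9ccccc9)c1)O3)[C@@H](O)[C@@H](c1ccc(OCc9ccccc9)c(OCc9ccccc9)c1)O2 | intermediate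
18 | epicatechin-(4β→6)-epicatechin-(4β→6)-epicatechin, CNP0163146.2 | Oc1cc(O)c2c(c1)O[C@H](c1ccc(O)c(O)c1)[C@H](O)[C@H]2c1c(O)cc2c(c1O)[C@H](c1c(O)cc3c(c1O)C[C@@H](O)[C@@H](c1ccc(O)c(O)c1)O3)[C@@H](O)[C@@H](c1ccc(O)c(O)c1)O2 | target

**Count**

Total steps: 14. Longest linear sequence: 12 (steps 1–3 and 6–14; steps 4–5 make the second partner for step 6).

**Steps most likely to fail**

Step 6 (key step). After the C3–C4 bond has formed, the zwitterion may pass its silyl group to the phenoxide, or be hydrolysed, faster than O1 closes onto C2, so that an open-chain adduct forms instead of the chroman. The fallback sets out from 4 and 7 and comes back at 11. It makes the two bonds in separate, known operations. A ZnCl2-promoted Mukaiyama–Michael addition of 7 to quinone methide 8 (generated from 4 with t-BuMgCl as before), followed by K2CO3/MeOH work-up, gives racemic 1-[3,4-bis(benzyloxy)phenyl]-3-[2-hydroxy-4,6-bis(benzyloxy)phenyl]-2-(tert-butyldimethylsilyloxy)propan-1-one F1. Acid-catalysed cyclodehydration (p-TsOH, PhMe, Dean–Stark), the usual route from 3-(2-hydroxyaryl)-1-arylpropan-1-ones to 2-aryl-4H-chromenes, then closes ring C through O1–C2 to enol ether 10, which is desilylated to 11 as in the second stage of step 7.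

Step 8. Racemisation of 11 may be slower than reduction, or the catalyst may select the carbonyl faces poorly, giving low enantiomeric purity or some trans alcohol. The fallback sets out from 11 and comes back at 12. Substrate-controlled reduction with LiBH(s-Bu)3 (THF, −78 °C; hydride anti to the 2-aryl group, the known cis-selective reduction of this ketone) gives racemic cis-5,7-bis(benzyloxy)-2-[3,4-bis(benzyloxy)phenyl]chroman-3-ol F2. This is resolved by preparative chromatography on a polysaccharide carbamate chiral stationary phase; the (2R,3R) enantiomer is 12.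

Step 13. Capture of the hindered dimeric C4 cation by the deactivated, flanked C6 of 13 may be slow, so that self-condensation through the free C6 of the upper unit of 16, or loss of the cation by elimination or hydrolysis, competes. The fallback sets out from 15 and 13 and comes back at 17; it reverses the order of assembly so that each cation is monomeric. Compound 15 is activated with AgBF4 (THF, 0 °C) in the presence of excess 13 to give the lower dimer [8-bromo-5,7,3',4'-tetra-O-benzylepicatechin]-(4β→6)-[8-bromo-5,7,3',4'-tetra-O-benzylepicatechin] F3, which has no C4 leaving group. The only open ring A position of F3 is C6 of its upper unit; it is arylated by the cation from 14 (BF3·OEt2, CH2Cl2, −78 °C, 14 added slowly) to give 17.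

**Further compounds**

F1 | step 6 | racemic 1-[3,4-bis(benzyloxy)phenyl]-3-[2-hydroxy-4,6-bis(benzyloxy)phenyl]-2-(tert-butyldimethylsilyloxy)propan-1-one | O=C(C(O[Si](C)(C)C(C)(C)C)Cc1c(O)cc(OCc9ccccc9)cc1OCc9ccccc9)c1ccc(OCc9ccccc9)c(OCc9ccccc9)c1
F2 | step 8 | racemic cis-5,7-bis(benzyloxy)-2-[3,4-bis(benzyloxy)phenyl]chroman-3-ol (both enantiomers) | C(c9ccccc9)Oc1cc(OCc9ccccc9)c2c(c1)O[C@H](c1ccc(OCc9ccccc9)c(OCc9ccccc9)c1)[C@H](O)C2.C(c9ccccc9)Oc1cc(OCc9ccccc9)c2c(c1)O[C@@H](c1ccc(OCc9ccccc9)c(OCc9ccccc9)c1)[C@@H](O)C2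
F3 | step 13 | [8-bromo-5,7,3',4'-tetra-O-benzylepicatechin]-(4β→6)-[8-bromo-5,7,3',4'-tetra-O-benzylepicatechin] | C(c9ccccc9)Oc1cc(OCc9ccccc9)c2c(c1Br)O[C@H](c1ccc(OCc9ccccc9)c(OCc9ccccc9)c1)[C@H](O)[C@H]2c1c(OCc9ccccc9)c(Br)c3c(c1OCc9ccccc9)C[C@@H](O)[C@@H](c1ccc(OCc9ccccc9)c(OCc9ccccc9)c1)O3
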